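**Strategy.** The route rests on cutting both bonds to C3'B, the only fully substituted sp3 carbon (side chains numbered ArCH2(C1')–C2'–C3'; A is the isopropenyl half, B the carbinol half). C3'B is bonded to the ether oxygen, two methyls and C2'B, so it is an acetone-derived ketal carbon with a carbon substituent where the second alkoxy group would be. In one operation (S)-auraptenol, made from osthol, is ketalised with 2-methoxypropene and the methoxy group is exchanged for ethynyl. This forms O–C3'B and C3'B–C2'B; no ring closes and both coumarin ring systems are spectators. The alkyne is then converted into the aryl-bearing S carbinol.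

Key step: step 3

Remarks on the chemistry:
- The usual D-fructose-derived Shi ketone is expected to give the R epoxide of a prenyl arene. Step 1 therefore uses the enantiomeric L-fructose-derived ketone (made from L-sorbose), which is assumed to be purchasable, as is Pd(Quinox)Cl2.
- Compound 7 is a 1,6-enyne: the terminal alkyne and the isopropenyl alkene are joined through the ether oxygen, with a gem-dimethyl group in the tether. Its C2'A–H is also placed for 1,5-hydride transfer to an activated alkyne. Hydration with carbophilic gold, mercury or platinum catalysts would compete with cycloisomerisation, so the methyl ketone is reached by semihydrogenation and Wacker oxidation instead.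

**Route**

Step 1
Reactants: 1 osthol (7-methoxy-8-(3-methylbut-2-enyl)coumarin)
Product: 2 (S)-meranzin, 8-{[(2S)-3,3-dimethyloxiran-2-yl]methyl}-7-methoxycoumarin
Conditions: L-fructose-derived Shi ketone (1,2:4,5-di-O-isopropylidene-β-L-erythro-2,3-hexodiulo-2,6-pyranose, 30 mol%), Oxone (2KHSO5·KHSO4·K2SO4), K2CO3, Bu4NHSO4 (cat.), MeCN–CH2(OMe)2 / aq. Na2B4O7–Na2EDTA buffer, pH ≈ 10.5, 0 °C
Reagents that add atoms: potassium peroxymonosulfate (active component of Oxone), [K+].[O-]S(=O)(=O)OO
Why: Shi asymmetric epoxidation, in which the dioxirane of the L-fructose-derived ketone should attack the electron-rich trisubstituted prenyl alkene through the spiro transition state on the face that makes C2'A S, while the electron-poor coumarin C3=C4 bond and the lactone are expected to survive the short exposure at 0 °C.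

Step 2
Reactants: 2 (S)-meranzin
Product: 3 (S)-auraptenol, 8-[(2S)-2-hydroxy-3-methylbut-3-enyl]-7-methoxycoumarin
Conditions: Al(OiPr)3 (2 equiv), toluene, 110 °C; aqueous tartrate work-up
Reagents that add atoms: none
Why: Aluminium isopropoxide-mediated isomerisation of a trisubstituted epoxide to an allylic alcohol, in which aluminium binds the epoxide oxygen and the tertiary C3'A–O bond breaks while an isopropoxide ligand removes a methyl proton in a cyclic syn elimination, so the C2'A–O bond is untouched and the S configuration (same priority order, same descriptor) is retained.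

Step 3
Reactants: 3 (S)-auraptenol; 4 2-methoxypropene; 5 potassium ethynyltrifluoroborate
Product: 7 (S)-auraptenyl 2-methylbut-3-yn-2-yl ether, via mixed methyl ketal 6 (not isolated)
Conditions: 4 (4 equiv), PPTS (5 mol%), CH2Cl2, 0 °C; Et3N (10 mol%), volatiles removed in vacuo; then 5 (3 equiv), BF3·OEt2 (3.5 equiv), MeCN–CH2Cl2, −40 → 0 °C
Reagents that add atoms: 2-methoxypropene (4), COC(C)=C; potassium ethynyltrifluoroborate (5), [K+].C#C[B-](F)(F)F
Why: Pyridinium tosylate protonates enol ether 4 at its CH2 terminus and the secondary hydroxyl of 3 attacks the planar 2-methoxyprop-2-yl cation, which gives ketal 6 and sidesteps any displacement at a fully substituted carbon; BF3 then abstracts fluoride from 5 (giving KBF4 and ethynyldifluoroborane), the borane binds the methoxy oxygen of 6, the ketal ionises to the oxocarbenium ion RO(+)=CMe2, and the ethynyl(methoxy)difluoroborate counter-ion passes its ethynyl group to the cationic carbon, forming C3'B–C2'B. The closest known reaction type is the BF3-promoted coupling of mixed acetals with potassium alkynyltrifluoroborates to give propargylic ethers; a ketone-derived ketal is its most demanding substrate class because the tertiary oxocarbenium ion can also lose a proton, although the enol ether so formed is re-protonated and re-enters the same pathway. No ring is closed and no stereocentre is created, and because the C2'A–O bond is never broken the S configuration of 3 is carried into 7. The selectivity required is departure of methoxide and not of the auraptenyl alkoxide: boron should favour the less hindered, more Lewis-basic methoxy oxygen, ionisation in the other sense only returns 3 after work-up, and cooling keeps the allylic C2'A–O bond intact. Excess 4 is stripped off before the Lewis acid is added so that no enol ether remains to add to the oxocarbenium ion.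

Step 4
Reactants: 7 (S)-auraptenyl 2-methylbut-3-yn-2-yl ether
Product: 8 (S)-auraptenyl 2-methylbut-3-en-2-yl ether
Conditions: H2 (1 atm, stopped after 1 equiv), Pd on CaCO3 poisoned with Pb(OAc)2 (Lindlar catalyst), quinoline, EtOAc, rt
Reagents that add atoms: none
Why: Lindlar semihydrogenation, in which the terminal alkyne binds the poisoned palladium surface much more strongly than the 1,1-disubstituted isopropenyl alkene, the coumarin C3=C4 bond or the new vinyl group, so one equivalent of H2 should be taken up selectively and the 1,6-enyne is removed before any metal-catalysed oxidation.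

Step 5
Reactants: 8 (S)-auraptenyl 2-methylbut-3-en-2-yl ether
Product: 9 methyl ketone, 7-methoxy-8-[(2S)-3-methyl-2-(2-methyl-3-oxobutan-2-yloxy)but-3-enyl]coumarin
Conditions: Pd(Quinox)Cl2 (Quinox = 2-(4,5-dihydrooxazol-2-yl)quinoline, 5 mol%), AgSbF6 (12 mol%), aq. t-BuOOH (70%, 12 equiv), CH2Cl2, 0 °C → rt
Reagents that add atoms: tert-butyl hydroperoxide, CC(C)(C)OO
Why: Wacker-type oxidation, in which cationic divalent palladium binds the monosubstituted vinyl group, the ligand-controlled peroxypalladation delivers oxygen to the internal carbon even next to an allylic oxygen, and O–O cleavage with 1,2-hydride shift gives the methyl ketone, while the 1,1-disubstituted isopropenyl alkene and the coumarin alkene are not substrates for this catalyst.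

Step 6
Reactants: 10 umbelliferone (7-hydroxycoumarin)
Product: 11 7-hydroxy-8-iodocoumarin
Conditions: I2, KI, 20% aq. NH3, rt; then dilute H2SO4
Reagents that add atoms: iodine, [I][I]
Why: Electrophilic aromatic iodination of the phenoxide, for which C8 (between the phenol oxygen and the ring oxygen) is the established site of monoiodination of umbelliferone under these conditions.

Step 7
Reactants: 11 7-hydroxy-8-iodocoumarin
Product: 12 8-iodo-7-methoxycoumarin
Conditions: MeI, K2CO3, acetone, reflux
Reagents that add atoms: iodomethane, CI
Why: Williamson O-methylation of the phenol, to which the lactone and the aryl iodide are inert.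

Step 8
Reactants: 9 methyl ketone; 12 8-iodo-7-methoxycoumarin
Product: 13 aryl ketone, 7-methoxy-8-[(2S)-2-{[4-(7-methoxy-2-oxochromen-8-yl)-2-methyl-3-oxobutan-2-yl]oxy}-3-methylbut-3-enyl]coumarin
Conditions: Pd(OAc)2 (5 mol%), XPhos (10 mol%), K3PO4 (2.5 equiv), toluene, 90 °C
Reagents that add atoms: 8-iodo-7-methoxycoumarin (12), COc1ccc2ccc(=O)oc2c1I
Why: Palladium-catalysed α-arylation of a ketone, in which 9 can enolise only toward its methyl group (the other α-carbon is quaternary), the weak base K3PO4 should spare both lactones, oxidative addition of 12 to zerovalent palladium and reductive elimination from the XPhos-bound arylpalladium enolate form C1'B–C8, and the two ortho substituents of the aryl group block a second arylation.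

Step 9
Reactants: 13 aryl ketone
Product: 14 target CNP0142500.1, (2'S) carbinol
Conditions: (R)-2-methyl-CBS-oxazaborolidine (20 mol%), catecholborane (2 equiv), toluene, −40 → −20 °C; aq. NaHCO3 work-up
Reagents that add atoms: none
Why: Corey–Bakshi–Shibata reduction, in which the (R)-oxazaborolidine binds the ketone oxygen anti to the larger, tertiary C3'B substituent and hydride from catecholborane is delivered to the face that gives the S carbinol at C2'B (reagent control, the remote C2'A centre having little influence), while catecholborane at low temperature should neither hydroborate the isopropenyl group nor reduce the lactones.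

**Compound list**

1 | osthol, 7-methoxy-8-(3-methylbut-2-enyl)coumarin | CC(C)=CCc1c(OC)ccc2ccc(=O)oc12 | starting material
2 | (S)-meranzin, 8-{[(2S)-3,3-dimethyloxiran-2-yl]methyl}-7-methoxycoumarin | CC1(C)O[C@H]1Cc1c(OC)ccc2ccc(=O)oc12 | intermediate
3 | (S)-auraptenol, 8-[(2S)-2-hydroxy-3-methylbut-3-enyl]-7-methoxycoumarin | C=C(C)[C@H](Cc1c(OC)ccc2ccc(=O)oc12)O | intermediate
4 | 2-methoxypropene | COC(C)=C | starting material
5 | potassium ethynyltrifluoroborate | [K+].C#C[B-](F)(F)F | starting material
6 | mixed methyl ketal, 7-methoxy-8-[(2S)-2-(2-methoxypropan-2-yloxy)-3-methylbut-3-enyl]coumarin (formed in the flask, not isolated) | C=C(C)[C@H](Cc1c(OC)ccc2ccc(=O)oc12)OC(C)(C)OC | intermediate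
7 | (S)-auraptenyl 2-methylbut-3-yn-2-yl ether | C=C(C)[C@H](Cc1c(OC)ccc2ccc(=O)oc12)OC(C)(C)C#C | intermediate
8 | (S)-auraptenyl 2-methylbut-3-en-2-yl ether | C=C(C)[C@H](Cc1c(OC)ccc2ccc(=O)oc12)OC(C)(C)C=C | intermediate
9 | methyl ketone, 7-methoxy-8-[(2S)-3-methyl-2-(2-methyl-3-oxobutan-2-yloxy)but-3-enyl]coumarin | C=C(C)[C@H](Cc1c(OC)ccc2ccc(=O)oc12)OC(C)(C)C(C)=O | intermediate
10 | umbelliferone, 7-hydroxycoumarin | Oc1ccc2ccc(=O)oc2c1 | starting material
11 | 7-hydroxy-8-iodocoumarin | Oc1ccc2ccc(=O)oc2c1I | intermediate
12 | 8-iodo-7-methoxycoumarin | COc1ccc2ccc(=O)oc2c1I | intermediate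
13 | aryl ketone, C2'B oxo precursor of the target | C=C(C)[C@H](Cc1c(OC)ccc2ccc(=O)oc12)OC(C)(C)C(=O)Cc1c(OC)ccc2ccc(=O)oc12 | intermediate
14 | CNP0142500.1, (2'S,2'S) bis-coumarin ether | C=C(C)[C@H](Cc1c(OC)ccc2ccc(=O)oc12)OC(C)(C)[C@@H](O)Cc1c(OC)ccc2ccc(=O)oc12 | target

**Step count**

Total steps: 9. Longest linear sequence: 7 steps (steps 1, 2, 3, 4, 5, 8, 9, from osthol); the aryl iodide branch adds steps 6 and 7.

**Steps most likely to fail, with fallbacks**

Step 3. Ionisation of the ketal in the wrong sense, or proton loss from the tertiary oxocarbenium ion, may outrun alkynyl transfer. The fallback sets out from 3 and returns at 7 through a Nicholas reaction, in which the alkyne is already attached to the tertiary carbon and the cation is stabilised by cobalt. Commercial 2-methylbut-3-yn-2-ol is complexed with Co2(CO)8 (CH2Cl2, rt) to give hexacarbonyl(μ-2-methylbut-3-yn-2-ol)dicobalt F1. BF3·OEt2 in CH2Cl2 at −20 °C ionises it to the cobalt-stabilised propargylic cation, which alcohol 3 captures to give the dicobalt hexacarbonyl complex of the propargyl ether F2. Oxidative decomplexation with (NH4)2Ce(NO3)6 in acetone at −20 °C then releases 7. It is done at once and without amine N-oxides, so that no Pauson–Khand reaction with the isopropenyl group can start.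

Step 5. Oxygen delivery to the internal carbon may be hindered by the adjacent quaternary ether carbon, leading to attack at the terminal carbon or to no turnover. The fallback sets out from 7 and returns at 9, replacing steps 4 and 5. Markovnikov hydrosilylation of the alkyne with triethoxysilane and [Cp*Ru(MeCN)3]PF6 (CH2Cl2, 0 °C, silane present before the catalyst is added) should place silicon on the internal carbon and give the α-(triethoxysilyl)vinyl ether F3. Tamao oxidation (KF, KHCO3, H2O2, THF–MeOH, 0 °C to rt) then converts the C–Si bond into the enol and hence into methyl ketone 9.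

Step 8. Enolate formation under basic conditions at 90 °C may lead to lactone opening or to conjugate addition to a coumarin, or the di-ortho-substituted iodide may couple too slowly. The fallback sets out from 9 and returns at 13 with a preformed, neutral enol nucleophile. Soft enolisation of 9 (TMSOTf, Et3N, CH2Cl2, −78 to 0 °C) gives the trimethylsilyl enol ether F4. This is coupled with 12 under fluoride activation and without a Brønsted base (Pd(OAc)2, P(t-Bu)3, Bu3SnF, toluene, 85 °C; arylation of a tin enolate formed in the flask) to give 13.

**Further compounds**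

F1 | step 3 | hexacarbonyl(μ-2-methylbut-3-yn-2-ol)dicobalt (written as its components) | CC(C)(O)C#C.[Co].[Co].[C-]#[O+].[C-]#[O+].[C-]#[O+].[C-]#[O+].[C-]#[O+].[C-]#[O+]
F2 | step 3 | dicobalt hexacarbonyl complex of ether 7 (written as its components) | C=C(C)[C@H](Cc1c(OC)ccc2ccc(=O)oc12)OC(C)(C)C#C.[Co].[Co].[C-]#[O+].[C-]#[O+].[C-]#[O+].[C-]#[O+].[C-]#[O+].[C-]#[O+]
F3 | step 5 | 7-methoxy-8-[(2S)-3-methyl-2-{[2-methyl-3-(triethoxysilyl)but-3-en-2-yl]oxy}but-3-enyl]coumarin | C=C(C)[C@H](Cc1c(OC)ccc2ccc(=O)oc12)OC(C)(C)C(=C)[Si](OCC)(OCC)OCC
F4 | step 8 | trimethylsilyl enol ether of 9, 7-methoxy-8-[(2S)-3-methyl-2-{[2-methyl-3-(trimethylsilyloxy)but-3-en-2-yl]oxy}but-3-enyl]coumarin | C=C(C)[C@H](Cc1c(OC)ccc2ccc(=O)oc12)OC(C)(C)C(=C)O[Si](C)(C)C
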